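**Assumptions**

- The SMILES is read as the aryl ester of (Z)-2-methylbut-2-enoic (angelic) acid, with both 2-methylbutanoyl groups (R) and the oxirane carbon (R). Thymol numbering is used: C-1 bears C-7H2O, C-3 bears the phenol oxygen, C-4 bears C-8, and C-8 bears C-9 (oxirane CH2) and C-10 (CH2O-acyl).
- (R)-2-Methylbutanoic acid, angelic anhydride, 2,2-dimethyl-1,3-dioxan-5-one, methyl 3-hydroxy-4-iodobenzoate and both antipodes of Ph-BOX are taken as purchasable.
- In the copper–bisoxazoline step the fixed requirement is sulfonylation of the pro-S hydroxymethyl group of 7, and the ligand enantiomer that gives this sense of induction is chosen by trial.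

## Structural features

The target is a thymol-type monoterpenoid triester: a 1,2,4-trisubstituted benzene ring with an aryl angelate at C-3, a benzylic C-7H2 esterified with (R)-2-methylbutanoic acid at C-1, and the fully substituted carbon C-8 at C-4. C-8 belongs to a 2,2-disubstituted oxirane (C-8, C-9, O) and also bears C-10H2, whose oxygen carries the second (R)-2-methylbutanoyl group. There are three stereocentres, none adjacent to another: C-8 (R) in the skeleton and the two acyl α-carbons (both R), which are bought with the acid; the only alkene is the Z-trisubstituted one of the angelate. The fragile groups are the tertiary benzylic oxirane ortho to an oxygenated ring carbon (labile to acid and Lewis acid, and to o-quinone methide formation once the phenol is free), the aryl angelate (an active ester that isomerises to the tiglate under nucleophilic catalysis and hands its acyl group to neighbouring alkoxides), the benzylic ester (hydrogenolysis) and the epimerisable α-centres of the 2-methylbutanoates. The real difficulty is C-8: a quaternary oxygenated carbon with no neighbouring stereocentre to relay from, whose two CH2O arms (C-9 and C-10) differ only in that one oxygen is tied back to C-8. Read the other way round, this is the feature the key step exploits: C-8, C-9 and C-10 with their three oxygens are a 2-arylglycerol whose two enantiotopic hydroxymethyl groups have been told apart. A second difficulty is the order of events at the end, because phenoxide, oxirane and aryl ester do not tolerate one another's usual reagents.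

## Logic of the disconnections

**14 ⇒ 11 + 12.** The O–C(acyl) bond of the aryl ester at C-3 is cut. It is the most labile bond of 14, so it is made last, and every earlier step is free of the Z-enoate and of an aryl ester next to alkoxides. The forward step must take the phenol oxygen from silyl ether to ester without leaving it free beside the oxirane, and without nucleophilic catalyst or heat.

**11 ⇒ 10.** The O–C-9 bond of the oxirane is cut. Closure by 3-exo-tet displacement of a primary sulfonate by the C-8 oxygen forms the ring without touching any bond at C-8, and the strained, acid-labile ring is absent from all earlier intermediates. The forward step needs a base that acts on the tertiary hydroxyl only and is consumed before esters or the silyl ether are attacked.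

**10 ⇒ 8 + 9 (twice).** The two alkyl ester C–O bonds at O-7 and O-10 are cut together, because the acyl groups are identical. This removes any need for a protecting group at C-7 anywhere in the route. The forward step must acylate two primary hydroxyls beside a tertiary one without epimerising 9.

**8 ⇒ 7 (key disconnection).** The S–O bond at O-9 is cut. Without the sulfonyl group the two arms at C-8 are identical, C-8 is no longer a stereocentre, and the only skeletal stereocentre of 14 is replaced by a mirror plane in an achiral precursor. In one sentence, the route is the enantiotopic-group-selective monosulfonylation of the Cs-symmetric 2-arylglycerol 7, which does not describe an olefin-epoxidation route. The forward step must select the pro-S hydroxymethyl group, ignore the benzylic hydroxyl and stop after one sulfonylation.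

**7 ⇒ 3 + 4.** The C-4–C-8 bond is cut (and the acetal of the adduct). An aryl nucleophile and a protected dihydroxyacetone deliver C-8, C-9, C-10 and all three oxygens in one C–C bond formation. The forward step needs an aryl metal that tolerates the ortho silyloxy group and a metal alkoxide at C-7, and that adds to 4 instead of enolising it.

**3 ⇒ 2 ⇒ 1.** These are functional-group changes only: reduction of the ester to C-7H2OH and silylation of the phenol. 1 already has the 1,3,4-substitution pattern, with iodine at the carbon that becomes C-4. The silyl group must be bulky enough to last until the final step.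

## Other disconnections considered

**Alternative 1:** (the first that comes to mind) Both C–O bonds of the oxirane are cut across C-8/C-9, leading to the 2-arylallylic alcohol A1. The forward key step is a Sharpless asymmetric epoxidation of A1 (Ti(OiPr)4, L-(+)-diisopropyl tartrate, TBHP) to the epoxy alcohol A2, followed by acylation to 11. The chosen plan is preferred on mechanism: A2 is a tertiary benzylic epoxy alcohol that is bound to Lewis-acidic Ti(IV) as it forms, and its ortho-oxygenated ring stabilises positive charge at C-8, so ring opening and Meinwald shift under the reaction conditions are the expected loss channel for this substrate class. The chosen plan sets C-8 in a robust acyclic sulfonate and makes the oxirane later with base only. It also has a self-correcting element (over-sulfonylation removes the minor enantiomer) that a face-selective oxidation lacks. Alternative 1 is, however, not longer than the chosen route, and is shorter if the benzylic hydroxyl is left free as in the fallback to step 4; it is rejected on mechanism, not on step count.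

**Alternative 2:** The C-8–C-10 bond is cut. The forward key step is deprotonation of the enantioenriched aryl oxirane A3 at C-8 (s-BuLi/TMEDA, −98 °C) and trapping of the oxiranyllithium with formaldehyde to give A4, an umpolung of the oxirane carbon with retention. The chosen plan is preferred for three reasons. The stereocentre would first have to be made in a separate asymmetric step on the monosubstituted oxirane (asymmetric epoxidation of the styrene or a hydrolytic kinetic resolution). The carbanion at C-8 sits 1,4 to the silicon of the ortho silyloxy group, so an O→C silyl shift (retro-Brook) competes, and with other ortho oxygen groups ortho-lithiation and carbenoid ring opening compete instead. A4 would also need two more protecting-group operations before 11 is reached.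

**Alternative 3:** The C-8–C-9 bond and the C-9–O bond are cut, removing the oxirane CH2 and leaving the α-acyloxy ketone A5. The forward key step is a catalytic asymmetric Corey–Chaykovsky methylene transfer (dimethyloxosulfonium methylide, chiral lanthanide–binaphthoxide catalyst) that would give 11 directly. The chosen plan is preferred on structure and mechanism: catalysts of this type distinguish a methyl group from a large group, whereas A5 has an ortho-substituted aryl and a CH2O-acyl group of similar demand on either side of the carbonyl. The ylide is also a strong base and nucleophile toward an enolisable α-acyloxy ketone (enolisation, acyl shift, ester attack), and A5 itself needs several steps.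

Key step: step 4

## Route

**Step 1**
Reactants: 1 methyl 3-hydroxy-4-iodobenzoate
Product: 2 methyl 4-iodo-3-[(triisopropylsilyl)oxy]benzoate
Conditions: TIPSCl (1.2 equiv), imidazole (2.5 equiv), DMF, rt
Reagents that add atoms: chlorotriisopropylsilane (TIPSCl), CC(C)[Si](Cl)(C(C)C)C(C)C
Why: O-silylation of a phenol. TIPS is chosen because it should survive DIBAL, the Grignard step, dilute acid, carbonate and alkoxide, is too bulky to move to the C-8 oxygen, and still leaves with fluoride in the last step.

**Step 2**
Reactants: 2 methyl 4-iodo-3-[(triisopropylsilyl)oxy]benzoate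
Product: 3 {4-iodo-3-[(triisopropylsilyl)oxy]phenyl}methanol
Conditions: DIBAL-H (2.5 equiv), CH2Cl2, −78 to 0 °C; aq. Rochelle salt
Reagents that add atoms: none
Why: DIBAL reduction of an aryl ester to the benzylic alcohol (C-7); the aryl iodide and the aryl silyl ether are inert to the hydride.

**Step 3**
Reactants: 3 {4-iodo-3-[(triisopropylsilyl)oxy]phenyl}methanol; 4 2,2-dimethyl-1,3-dioxan-5-one
Product: 7 2-{4-(hydroxymethyl)-2-[(triisopropylsilyl)oxy]phenyl}propane-1,2,3-triol, via arylmagnesium alkoxide 5 (not isolated), via dioxanol adduct 6 (not isolated)
Conditions: i-PrMgCl·LiCl (2.2 equiv), THF, −20 to 0 °C; 4 (1.3 equiv), −30 to 0 °C; then 1 M aq. HCl, THF, rt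
Reagents that add atoms: none
Why: Iodine–magnesium exchange (the first equivalent deprotonates the C-7 hydroxyl) gives 5, which adds to the ketone of 4 and forms the C-4–C-8 bond together with the whole C-8/C-9/C-10 glycerol unit; magnesium is used because o-lithioaryl silyl ethers undergo O→C silyl shift. Dilute acid then hydrolyses the 1,3-dioxane acetal of 6 while the aryl TIPS ether should survive; 7 is achiral because C-8 carries two identical CH2OH groups.

**Step 4**
Reactants: 7 2-{4-(hydroxymethyl)-2-[(triisopropylsilyl)oxy]phenyl}propane-1,2,3-triol
Product: 8 (2S)-2,3-dihydroxy-2-{4-(hydroxymethyl)-2-[(triisopropylsilyl)oxy]phenyl}propyl 4-methylbenzenesulfonate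
Conditions: TsCl (1.05 equiv), Cu(OTf)2 (5 mol %), Ph-BOX (6 mol %, enantiomer giving (S)-8), K2CO3 (1.5 equiv), MeCN, 0 °C
Reagents that add atoms: 4-methylbenzenesulfonyl chloride (TsCl), Cc1ccc(cc1)S(Cl)(=O)=O
Why: The Cu(II)–bisoxazoline complex binds the C-8 hydroxyl and one of the two enantiotopic CH2OH groups of 7 as a five-membered chelate; coordination acidifies the bound primary hydroxyl enough for carbonate to deprotonate it, the copper alkoxide is sulfonylated by TsCl, and the product is released so that the catalyst turns over. The closest known reaction type is the copper–bisoxazoline-catalysed desymmetrising monoacylation or monosulfonylation of meso-1,2-diols and of 2-substituted glycerols. No ring is closed. The new stereocentre C-8 arises by group selection and is controlled by the C2-symmetric ligand alone: of the two diastereomeric chelates, the reactive one should place the bulky ortho-silyloxyaryl group in an open quadrant and the small free CH2OH arm toward a ligand phenyl group, so that a single arm (required: the pro-S arm, giving (S)-8) is tosylated. Chemoselectivity over the C-7 benzylic hydroxyl follows from the mechanism, because a hydroxyl that cannot chelate is neither acidified nor deprotonated by K2CO3, and the tertiary hydroxyl is too hindered to react. Mono-sulfonylation is secured by the stoichiometry of TsCl, and over-reaction should help: in the minor enantiomer the remaining free arm is the one the catalyst prefers, so it should be consumed faster to the bis-sulfonate and raise the enantiomeric purity of 8. A sulfonate is used as the differentiating group because it cannot migrate between O-9, O-8 and O-10 (which would racemise C-8) and because it is already the leaving group needed for the oxirane.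

**Step 5**
Reactants: 8 (2S)-2,3-dihydroxy-2-{4-(hydroxymethyl)-2-[(triisopropylsilyl)oxy]phenyl}propyl 4-methylbenzenesulfonate; 9 (2R)-2-methylbutanoic acid
Product: 10 (2S)-2-hydroxy-2-[4-({[(2R)-2-methylbutanoyl]oxy}methyl)-2-[(triisopropylsilyl)oxy]phenyl]-3-(tosyloxy)propyl (2R)-2-methylbutanoate
Conditions: 9 (2.4 equiv), EDC·HCl (2.6 equiv), DMAP (0.2 equiv), CH2Cl2, 0 °C to rt
Reagents that add atoms: none
Why: Steglich esterification of the two primary hydroxyls (O-7 and O-10) in one operation; the tertiary C-8 hydroxyl is inert, and carbodiimide activation at low temperature with catalytic DMAP should leave the α-centre of 9 intact. Any premature closure to the oxirane would be acylated on to 11 and so is not lost.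

**Step 6**
Reactants: 10 (2S)-2-hydroxy-2-[4-({[(2R)-2-methylbutanoyl]oxy}methyl)-2-[(triisopropylsilyl)oxy]phenyl]-3-(tosyloxy)propyl (2R)-2-methylbutanoate
Product: 11 {(2R)-2-[4-({[(2R)-2-methylbutanoyl]oxy}methyl)-2-[(triisopropylsilyl)oxy]phenyl]oxiran-2-yl}methyl (2R)-2-methylbutanoate
Conditions: KOt-Bu (1.05 equiv), THF, −40 to −10 °C
Reagents that add atoms: none
Why: Intramolecular Williamson etherification (3-exo-tet): the C-8 alkoxide displaces the primary tosylate at C-9, no bond to C-8 is broken, and the configuration set in step 4 is carried over (the descriptor changes from S to R only because the CIP ranking of the arms changes). One equivalent of base at low temperature should be consumed by the hydroxyl before esters are attacked, and transfer of a TIPS group to a tertiary alkoxide is sterically prohibitive.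

**Step 7**
Reactants: 11 {(2R)-2-[4-({[(2R)-2-methylbutanoyl]oxy}methyl)-2-[(triisopropylsilyl)oxy]phenyl]oxiran-2-yl}methyl (2R)-2-methylbutanoate; 12 (2Z)-2-methylbut-2-enoic anhydride (angelic anhydride)
Product: 14 {(2R)-2-[2-{[(2Z)-2-methylbut-2-enoyl]oxy}-4-({[(2R)-2-methylbutanoyl]oxy}methyl)phenyl]oxiran-2-yl}methyl (2R)-2-methylbutanoate, via tetrabutylammonium phenoxide 13 (not isolated)
Conditions: 12 (1.5 equiv), TBAF (1.1 equiv, 1 M in THF, added last), THF, −40 °C; pH 7 buffer
Reagents that add atoms: none
Why: Fluoride-triggered exchange of O-silyl for O-acyl: fluoride cleaves the aryl O–Si bond and phenoxide 13 is acylated by 12 as it forms, so neither a free phenol nor a long-lived phenoxide sits next to the oxirane. No DMAP, phosphine or heat is present, which are the usual causes of angelate-to-tiglate isomerisation, and the Z geometry is that of 12.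

## Compound list

1 | methyl 3-hydroxy-4-iodobenzoate | COC(=O)c1ccc(I)c(O)c1 | starting material
2 | methyl 4-iodo-3-[(triisopropylsilyl)oxy]benzoate | COC(=O)c1ccc(I)c(O[Si](C(C)C)(C(C)C)C(C)C)c1 | intermediate
3 | {4-iodo-3-[(triisopropylsilyl)oxy]phenyl}methanol | OCc1ccc(I)c(O[Si](C(C)C)(C(C)C)C(C)C)c1 | intermediate
4 | 2,2-dimethyl-1,3-dioxan-5-one | CC1(C)OCC(=O)CO1 | starting material
5 | chloromagnesium {4-(chloromagnesio)-3-[(triisopropylsilyl)oxy]phenyl}methanolate (not isolated) | Cl[Mg]OCc1ccc([Mg]Cl)c(O[Si](C(C)C)(C(C)C)C(C)C)c1 | intermediate
6 | 5-{4-(hydroxymethyl)-2-[(triisopropylsilyl)oxy]phenyl}-2,2-dimethyl-1,3-dioxan-5-ol (not isolated) | CC1(C)OCC(O)(CO1)c1ccc(CO)cc1O[Si](C(C)C)(C(C)C)C(C)C | intermediate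
7 | 2-{4-(hydroxymethyl)-2-[(triisopropylsilyl)oxy]phenyl}propane-1,2,3-triol (achiral) | OCC(O)(CO)c1ccc(CO)cc1O[Si](C(C)C)(C(C)C)C(C)C | intermediate
8 | (2S)-2,3-dihydroxy-2-{4-(hydroxymethyl)-2-[(triisopropylsilyl)oxy]phenyl}propyl 4-methylbenzenesulfonate | Cc1ccc(cc1)S(=O)(=O)OC[C@@](O)(CO)c1ccc(CO)cc1O[Si](C(C)C)(C(C)C)C(C)C | intermediate
9 | (2R)-2-methylbutanoic acid | CC[C@@H](C)C(=O)O | starting material
10 | (2S)-2-hydroxy-2-[4-({[(2R)-2-methylbutanoyl]oxy}methyl)-2-[(triisopropylsilyl)oxy]phenyl]-3-(tosyloxy)propyl (2R)-2-methylbutanoate | CC[C@@H](C)C(=O)OC[C@](O)(COS(=O)(=O)c1ccc(C)cc1)c1ccc(COC(=O)[C@H](C)CC)cc1O[Si](C(C)C)(C(C)C)C(C)C | intermediate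
11 | {(2R)-2-[4-({[(2R)-2-methylbutanoyl]oxy}methyl)-2-[(triisopropylsilyl)oxy]phenyl]oxiran-2-yl}methyl (2R)-2-methylbutanoate | CC[C@@H](C)C(=O)OC[C@]1(CO1)c1ccc(COC(=O)[C@H](C)CC)cc1O[Si](C(C)C)(C(C)C)C(C)C | intermediate
12 | (2Z)-2-methylbut-2-enoic anhydride (angelic anhydride) | C/C=C(/C)C(=O)OC(=O)/C(C)=C\C | starting material
13 | tetrabutylammonium 5-({[(2R)-2-methylbutanoyl]oxy}methyl)-2-[(2R)-2-({[(2R)-2-methylbutanoyl]oxy}methyl)oxiran-2-yl]phenolate (not isolated) | CC[C@@H](C)C(=O)OC[C@]1(CO1)c1ccc(COC(=O)[C@H](C)CC)cc1[O-].CCCC[N+](CCCC)(CCCC)CCCC | intermediate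
14 | {(2R)-2-[2-{[(2Z)-2-methylbut-2-enoyl]oxy}-4-({[(2R)-2-methylbutanoyl]oxy}methyl)phenyl]oxiran-2-yl}methyl (2R)-2-methylbutanoate | C/C=C(/C)C(=O)Oc1cc(COC(=O)[C@H](C)CC)ccc1[C@]1(COC(=O)[C@H](C)CC)CO1 | target

## Step count and least certain steps

Total step count: 7. Longest linear sequence: 7 steps (1 → 14); 4, 9 and 12 are purchased.

**Step 4 (key step).** Three things are most likely to go wrong.
- Enantiotopic-group selectivity may erode, because the bulky ortho-silyloxyaryl group at C-8 may distort the copper chelate on which the discrimination rests.
- Sulfonylation may compete at the unactivated benzylic hydroxyl.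
- Over-sulfonylation may go too far and cost material.

The fallback gives up group selection for face selection. It sets out from 3, which is coupled (Stille, Pd(PPh3)4, copper(I) thiophene-2-carboxylate, NMP, rt) with 2-(tributylstannyl)prop-2-en-1-ol to give 2-{4-(hydroxymethyl)-2-[(triisopropylsilyl)oxy]phenyl}prop-2-en-1-ol F1. Sharpless asymmetric epoxidation (Ti(OiPr)4, L-(+)-diisopropyl tartrate, TBHP, 4 Å sieves, CH2Cl2, −20 °C; only the allylic hydroxyl directs) should then give [(2S)-2-{4-(hydroxymethyl)-2-[(triisopropylsilyl)oxy]phenyl}oxiran-2-yl]methanol F2. Acylation of both primary hydroxyls with 9 (EDC, DMAP) comes back to the route at 11. The price is the Ti(IV) lability discussed under Alternative 1.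

**Step 3.** The most likely failure is proton transfer from the α-CH2 groups of 4 to the hindered, ortho-substituted aryl–magnesium bond (enolisation instead of addition), made worse if the iodine–magnesium exchange is slow next to the magnesium alkoxide. The fallback changes the electrophile and the oxidation level at which C-9 and C-10 arrive. It sets out from 3, converted into 5 as before, and adds non-enolisable diethyl oxomalonate at −78 °C to give diethyl 2-hydroxy-2-{4-(hydroxymethyl)-2-[(triisopropylsilyl)oxy]phenyl}propanedioate F3. Reduction of both esters (LiBH4, THF/MeOH, 0 °C) comes back to the route at 7.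

**Step 7.** The most likely failures are Z→E isomerisation of the angeloyl group by reversible conjugate addition of fluoride or carboxylate, opening of the oxirane by the transient phenoxide before it is acylated, and fluoride-induced ester cleavage. The fallback builds the Z double bond last instead of importing it. It sets out from 11, which is carried through the same fluoride-triggered exchange with 2-[bis(2,2,2-trifluoroethoxy)phosphoryl]propanoyl chloride in place of 12. This gives 5-({[(2R)-2-methylbutanoyl]oxy}methyl)-2-[(2R)-2-({[(2R)-2-methylbutanoyl]oxy}methyl)oxiran-2-yl]phenyl 2-[bis(2,2,2-trifluoroethoxy)phosphoryl]propanoate F4. A Still–Gennari olefination with acetaldehyde (KHMDS, 18-crown-6, THF, −78 °C) should form the Z-trisubstituted enoate on the finished aryl ester and comes back to the route at 14.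

## Further compounds

F1 | step 4 | 2-{4-(hydroxymethyl)-2-[(triisopropylsilyl)oxy]phenyl}prop-2-en-1-ol | C=C(CO)c1ccc(CO)cc1O[Si](C(C)C)(C(C)C)C(C)C
F2 | step 4 | [(2S)-2-{4-(hydroxymethyl)-2-[(triisopropylsilyl)oxy]phenyl}oxiran-2-yl]methanol | OC[C@]1(CO1)c1ccc(CO)cc1O[Si](C(C)C)(C(C)C)C(C)C
F3 | step 3 | diethyl 2-hydroxy-2-{4-(hydroxymethyl)-2-[(triisopropylsilyl)oxy]phenyl}propanedioate | CCOC(=O)C(O)(C(=O)OCC)c1ccc(CO)cc1O[Si](C(C)C)(C(C)C)C(C)C
F4 | step 7 | 5-({[(2R)-2-methylbutanoyl]oxy}methyl)-2-[(2R)-2-({[(2R)-2-methylbutanoyl]oxy}methyl)oxiran-2-yl]phenyl 2-[bis(2,2,2-trifluoroethoxy)phosphoryl]propanoate | CC(C(=O)Oc1cc(COC(=O)[C@H](C)CC)ccc1[C@]1(COC(=O)[C@H](C)CC)CO1)P(=O)(OCC(F)(F)F)OCC(F)(F)F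
A1 | alternative 1 | {4-(3-hydroxyprop-1-en-2-yl)-3-[(triisopropylsilyl)oxy]phenyl}methyl (2R)-2-methylbutanoate | C=C(CO)c1ccc(COC(=O)[C@H](C)CC)cc1O[Si](C(C)C)(C(C)C)C(C)C
A2 | alternative 1 | {4-[(2S)-2-(hydroxymethyl)oxiran-2-yl]-3-[(triisopropylsilyl)oxy]phenyl}methyl (2R)-2-methylbutanoate | OC[C@]1(CO1)c1ccc(COC(=O)[C@H](C)CC)cc1O[Si](C(C)C)(C(C)C)C(C)C
A3 | alternative 2 | tert-butyl(dimethyl)({4-[(2R)-oxiran-2-yl]-3-[(triisopropylsilyl)oxy]phenyl}methoxy)silane | CC(C)(C)[Si](C)(C)OCc1ccc([C@@H]2CO2)c(O[Si](C(C)C)(C(C)C)C(C)C)c1
A4 | alternative 2 | [(2S)-2-{4-({[tert-butyl(dimethyl)silyl]oxy}methyl)-2-[(triisopropylsilyl)oxy]phenyl}oxiran-2-yl]methanol | OC[C@]1(CO1)c1ccc(CO[Si](C)(C)C(C)(C)C)cc1O[Si](C(C)C)(C(C)C)C(C)C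
A5 | alternative 3 | 2-[4-({[(2R)-2-methylbutanoyl]oxy}methyl)-2-[(triisopropylsilyl)oxy]phenyl]-2-oxoethyl (2R)-2-methylbutanoate | CC[C@@H](C)C(=O)OCC(=O)c1ccc(COC(=O)[C@H](C)CC)cc1O[Si](C(C)C)(C(C)C)C(C)C
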